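**Plan**

- Ring atoms are numbered C1 (isopropenyl-bearing) round to C14 (acetoxy-bearing), with methyls on C4, C8 and C12 and carbinols at C9 and C10. The 14-membered ring holds the E-C11=C12(Me) alkene directly beside the C10 carbinol; this allylic alcohol is the trace of a C10 propargylic alcohol, so C11≡C12 can serve as the ring-closing bond.
- Retrosynthetic cuts, in order: the C12–CH3 bond and the protecting groups; the ring at C11≡C12 (metathesis of two propynyl ends); the C2–C3 diene bond; then C5–C6 and C7=C8 in the west half, and C1–isopropenyl and C12–C13 in the east half.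
- Forward: a tartrate ketal is grown at both ends into the C3–C11 enediyne, and a glycidic ester gives the C12–C2 Z-iodo-diene. The two are joined at C2–C3, the single carbocycle closes at C11≡C12, and the alkyne is then converted into the methyl-bearing E-alkene before the acetate is installed.
- Stereochemistry: C9 and C10 come unchanged from D-tartaric acid and C14 from methyl (S)-glycidate. E-C7=C8 comes from a Horner–Wadsworth–Emmons reaction, E-C3=C4 from syn-carboalumination, Z-C1=C2 from hydroxyl-directed anti-carbomagnesiation, and E-C11=C12 from hydroxyl-directed trans-hydroalumination.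

Key step: step 16

Remark: descriptors given for the macrocyclic compounds use the ring numbering above; the purchased ketal diester and glycidic ester are taken as enantiopure.

**Route**

Step 1
Reactants: 1 dimethyl (4S,5S)-2,2-dimethyl-1,3-dioxolane-4,5-dicarboxylate
Product: 2 (4S,5S)-N4,N5-dimethoxy-N4,N5,2,2-tetramethyl-1,3-dioxolane-4,5-dicarboxamide
Conditions: MeNH(OMe)·HCl, i-PrMgCl, THF, −20 → 0 °C
Reagents that add atoms: N,O-dimethylhydroxylamine hydrochloride, CNOC.Cl
Why: Weinreb amide formation by aminolysis of both esters with the chloromagnesium amide of N,O-dimethylhydroxylamine; the trans-fused ketal is the stable diastereomer, so C9 and C10 are not at risk.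

Step 2
Reactants: 2 (4S,5S)-N4,N5-dimethoxy-N4,N5,2,2-tetramethyl-1,3-dioxolane-4,5-dicarboxamide
Product: 3 (4S,5S)-5-acetyl-N-methoxy-N,2,2-trimethyl-1,3-dioxolane-4-carboxamide
Conditions: MeMgBr (1.2 equiv), THF, −15 °C; aq NH4Cl
Reagents that add atoms: methylmagnesium bromide, C[Mg]Br
Why: Weinreb ketone synthesis used as a desymmetrisation, in which the first methyl addition gives a magnesium-chelated tetrahedral adduct that survives to work-up and is expected to tie up the neighbouring amide, so one equivalent of MeMgBr should stop at the mono-ketone.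

Step 3
Reactants: 3 (4S,5S)-5-acetyl-N-methoxy-N,2,2-trimethyl-1,3-dioxolane-4-carboxamide
Product: 4 ethyl (2E)-3-[(4R,5S)-5-[methoxy(methyl)carbamoyl]-2,2-dimethyl-1,3-dioxolan-4-yl]but-2-enoate
Conditions: (EtO)2P(O)CH2CO2Et, NaH, THF, 0 °C → rt
Reagents that add atoms: triethyl phosphonoacetate, CCOC(=O)CP(=O)(OCC)OCC
Why: Horner–Wadsworth–Emmons olefination of an α-alkoxy methyl ketone under thermodynamic control, which should place the ester trans to the bulky dioxolanyl group and so give the E-C7=C8 alkene; the Weinreb amide is inert to the phosphonate anion.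

Step 4
Reactants: 4 ethyl (2E)-3-[(4R,5S)-5-[methoxy(methyl)carbamoyl]-2,2-dimethyl-1,3-dioxolan-4-yl]but-2-enoate
Product: 5 (4S,5R)-5-[(2E)-4-hydroxybut-2-en-2-yl]-2,2-dimethyl-1,3-dioxolane-4-carbaldehyde
Conditions: i-Bu2AlH (4 equiv), CH2Cl2, −78 °C; aq potassium sodium tartrate
Reagents that add atoms: none
Why: Hydride reduction with i-Bu2AlH, in which the enoate is taken to the allylic alcohol by 1,2-reduction while the Weinreb amide stops at its aluminium-chelated hemiaminal and gives the aldehyde only on hydrolysis.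

Step 5
Reactants: 5 (4S,5R)-5-[(2E)-4-hydroxybut-2-en-2-yl]-2,2-dimethyl-1,3-dioxolane-4-carbaldehyde
Product: 6 (2E)-3-[(4R,5R)-5-ethynyl-2,2-dimethyl-1,3-dioxolan-4-yl]but-2-en-1-ol
Conditions: dimethyl (1-diazo-2-oxopropyl)phosphonate, K2CO3, MeOH, 0 °C → rt
Reagents that add atoms: dimethyl (1-diazo-2-oxopropyl)phosphonate, COP(=O)(OC)C(=[N+]=[N-])C(C)=O
Why: Seyferth–Gilbert homologation in its Ohira–Bestmann form turns the aldehyde into the terminal alkyne whose inner carbon is C11; the free allylic alcohol is tolerated and the trans-ketal is the favoured epimer should C10 equilibrate.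

Step 6
Reactants: 6 (2E)-3-[(4R,5R)-5-ethynyl-2,2-dimethyl-1,3-dioxolan-4-yl]but-2-en-1-ol
Product: 7 (4R,5R)-4-[(2E)-4-bromobut-2-en-2-yl]-5-ethynyl-2,2-dimethyl-1,3-dioxolane
Conditions: CBr4, PPh3, CH2Cl2, −20 → 0 °C
Reagents that add atoms: tetrabromomethane, BrC(Br)(Br)Br
Why: Appel bromination of the primary allylic alcohol under neutral conditions, which should proceed without allylic transposition and leave alkyne and ketal alone.

Step 7
Reactants: 7 (4R,5R)-4-[(2E)-4-bromobut-2-en-2-yl]-5-ethynyl-2,2-dimethyl-1,3-dioxolane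
Product: 9 trimethyl{(5E)-6-[(4R,5R)-2,2-dimethyl-5-(prop-1-yn-1-yl)-1,3-dioxolan-4-yl]hept-5-en-1-yn-1-yl}silane, via lithium acetylide 8 (not isolated)
Conditions: Me3SiC≡CCH3 (2.5 equiv), n-BuLi (2.4 equiv), THF, −78 → −20 °C; then 7, −78 °C; then MeI, DMPU, −78 °C → rt
Reagents that add atoms: 1-(trimethylsilyl)propyne, CC#C[Si](C)(C)C; iodomethane, CI
Why: Alkylation of a propargylic organolithium by SN2 at the primary allylic bromide forms C5–C6, the silyl group steering attack to the propargyl terminus; the first equivalent of the reagent deprotonates the ethynyl group and MeI then caps that acetylide (acetylide alkylation) to give the C11 propynyl end.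

Step 8
Reactants: 9 trimethyl{(5E)-6-[(4R,5R)-2,2-dimethyl-5-(prop-1-yn-1-yl)-1,3-dioxolan-4-yl]hept-5-en-1-yn-1-yl}silane
Product: 10 (4R,5R)-4-[(2E)-hept-2-en-6-yn-2-yl]-2,2-dimethyl-5-(prop-1-yn-1-yl)-1,3-dioxolane
Conditions: K2CO3 (cat.), MeOH, rt
Reagents that add atoms: none
Why: Protodesilylation of the alkynylsilane by methoxide frees the C3≡C4 terminal alkyne; the methyl-capped alkyne and the ketal are inert.

Step 9
Reactants: 11 methyl (2S)-oxirane-2-carboxylate; 12 propyne
Product: 14 methyl (2S)-2-hydroxyhex-4-ynoate, via prop-1-ynyllithium 13 (not isolated)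
Conditions: 12, n-BuLi, THF, −78 °C; BF3·OEt2; then 11, −78 °C
Reagents that add atoms: none
Why: BF3-mediated epoxide alkynylation, in which the lithium acetylide–BF3 pair attacks the unsubstituted C3 of the glycidate by SN2 at a temperature where the ester is not attacked, so the C2 stereocentre (the future C14) is untouched.

Step 10
Reactants: 14 methyl (2S)-2-hydroxyhex-4-ynoate
Product: 15 methyl (2S)-2-[(triethylsilyl)oxy]hex-4-ynoate
Conditions: Et3SiCl, imidazole, CH2Cl2, 0 °C → rt
Reagents that add atoms: chlorotriethylsilane, CC[Si](Cl)(CC)CC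
Why: Silyl ether formation at the secondary alcohol so that the ester can be reduced to the aldehyde stage.

Step 11
Reactants: 15 methyl (2S)-2-[(triethylsilyl)oxy]hex-4-ynoate
Product: 16 (2S)-2-[(triethylsilyl)oxy]hex-4-ynal
Conditions: i-Bu2AlH (1.1 equiv), CH2Cl2, −78 °C; MeOH, aq potassium sodium tartrate
Reagents that add atoms: none
Why: Partial reduction of an α-silyloxy ester with i-Bu2AlH at −78 °C, where the tetrahedral aluminium hemiacetal persists until quench and delivers the aldehyde.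

Step 12
Reactants: 16 (2S)-2-[(triethylsilyl)oxy]hex-4-ynal
Product: 18 (3S)-hepta-1,5-diyn-3-ol, via triethylsilyl diyne 17 (not isolated)
Conditions: dimethyl (1-diazo-2-oxopropyl)phosphonate, K2CO3, MeOH, 0 °C → rt; then aq HCl (1 M), rt
Reagents that add atoms: dimethyl (1-diazo-2-oxopropyl)phosphonate, COP(=O)(OC)C(=[N+]=[N-])C(C)=O
Why: Ohira–Bestmann homologation makes the terminal C1≡C2 alkyne and dilute acid then cleaves the labile triethylsilyl ether in the same flask; short exposure to carbonate at 0 °C should keep the α-silyloxy aldehyde from racemising.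

Step 13
Reactants: 18 (3S)-hepta-1,5-diyn-3-ol; 19 isopropenylmagnesium bromide
Product: 21 (1Z,3S)-1-iodo-2-(prop-1-en-2-yl)hept-1-en-5-yn-3-ol, via cyclic alkenylmagnesium alkoxide 20 (not isolated)
Conditions: 19 (3.5 equiv), CuI (10 mol%), THF, −10 °C → rt; then I2, THF, −40 → 0 °C
Reagents that add atoms: iodine, II
Why: Copper-catalysed hydroxyl-directed anti-carbomagnesiation of a propargylic alcohol, in which the magnesium alkoxide delivers isopropenyl to C1 and magnesium to C2 on opposite faces to give a five-membered oxamagnesacycle with C2–Mg cis to C14, and iodinolysis with retention gives the Z-iodide; the terminal propargylic alkyne should react well before the internal homopropargylic one.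

Step 14
Reactants: 21 (1Z,3S)-1-iodo-2-(prop-1-en-2-yl)hept-1-en-5-yn-3-ol
Product: 22 tert-butyl{[(1Z,3S)-1-iodo-2-(prop-1-en-2-yl)hept-1-en-5-yn-3-yl]oxy}dimethylsilane
Conditions: t-BuMe2SiOTf, 2,6-lutidine, CH2Cl2, −78 → 0 °C
Reagents that add atoms: tert-butyldimethylsilyl trifluoromethanesulfonate, CC(C)(C)[Si](C)(C)OS(=O)(=O)C(F)(F)F
Why: Silyl ether formation at the hindered allylic alcohol with the silyl triflate masks C14–OH for the organometallic steps ahead.

Step 15
Reactants: 10 (4R,5R)-4-[(2E)-hept-2-en-6-yn-2-yl]-2,2-dimethyl-5-(prop-1-yn-1-yl)-1,3-dioxolane; 22 tert-butyl{[(1Z,3S)-1-iodo-2-(prop-1-en-2-yl)hept-1-en-5-yn-3-yl]oxy}dimethylsilane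
Product: 24 methyl-capped seco-diyne (4R,5R)-4-[(2E,6E,8Z,10S)-10-(tert-butyldimethylsilyloxy)-6-methyl-9-(prop-1-en-2-yl)tetradeca-2,6,8-trien-12-yn-2-yl]-2,2-dimethyl-5-(prop-1-yn-1-yl)-1,3-dioxolane, via alkenyldimethylalane 23 (not isolated)
Conditions: Me3Al (3 equiv), Cp2ZrCl2 (0.25 equiv), H2O (1.5 equiv), CH2Cl2, −25 °C; volatiles removed; then 22, ZnCl2 (0.3 equiv), Pd(PPh3)4 (5 mol%), THF, rt
Reagents that add atoms: trimethylaluminium, C[Al](C)C
Why: Zirconium-catalysed syn-carboalumination of the terminal alkyne (Negishi carboalumination) puts methyl on C4 and aluminium on C3 cis to it (E-C3=C4), and palladium/zinc-catalysed Negishi cross-coupling of this alkenylalane with the Z-iodide forms C2–C3 with retention at both alkenes; the terminal alkyne should carbometalate far faster than the two methyl-capped ones.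

Step 16
Reactants: 24 methyl-capped seco-diyne
Product: 25 14-membered cycloalkyne (1Z,3E,7E,9R,10R,14S)-14-(tert-butyldimethylsilyloxy)-9,10-(isopropylidenedioxy)-4,8-dimethyl-1-(prop-1-en-2-yl)cyclotetradeca-1,3,7-trien-11-yne
Conditions: (4-MeOC6H4C≡)Mo(OSiPh3)3 (15 mol%), 5 Å molecular sieves, toluene (2 mM), rt → 60 °C
Reagents that add atoms: none
Why: The molybdenum alkylidyne adds to one methyl-capped alkyne by [2+2] cycloaddition to give a metallacyclobutadiene, which cycloreverts with loss of the cap as but-2-yne to leave a substrate-bound alkylidyne; this engages the second alkyne intramolecularly in the same cycloaddition–cycloreversion sequence and releases the C11≡C12 triple bond. The closest known reaction type is ring-closing alkyne metathesis of α,ω-diynes with silanolate-supported molybdenum alkylidynes. The 14-membered carbocycle, the only carbocycle made in the route, closes end-to-end by metathesis of the C11 and C12 alkyne termini under high dilution, driven by adsorption of but-2-yne on the molecular sieves. No stereocentre is formed; C9, C10 and C14 are spectators and no alkene geometry is at stake because the new unit is linear. The step needs chemoselectivity for the two alkynes over four alkenes, including the cross-conjugated triene, and tolerance of silyl ether and ketal, which the alkylidyne provides because it does not engage C=C bonds. It also needs ring closure to win over oligomerisation, which dilution, the Z-C1=C2/E-C3=C4 diene and the trans-ketal should secure by turning the chain ends toward each other.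

Step 17
Reactants: 25 14-membered cycloalkyne
Product: 26 (1Z,3E,7E,9R,10R,14S)-14-(tert-butyldimethylsilyloxy)-4,8-dimethyl-1-(prop-1-en-2-yl)cyclotetradeca-1,3,7-trien-11-yne-9,10-diol
Conditions: AcOH/H2O (4:1), 40 °C
Reagents that add atoms: none
Why: Acid-catalysed ketal hydrolysis frees the C9,C10 diol needed to direct the next step; the hindered secondary silyl ether at C14 should survive aqueous acetic acid.

Step 18
Reactants: 26 cycloalkyne diol
Product: 28 (1Z,3E,7E,11Z,9R,10R,14S)-14-(tert-butyldimethylsilyloxy)-12-iodo-4,8-dimethyl-1-(prop-1-en-2-yl)cyclotetradeca-1,3,7,11-tetraene-9,10-diol, via cyclic alkenylalanate 27 (not isolated)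
Conditions: NaAlH2(OCH2CH2OMe)2, THF, 0 °C → rt; EtOAc; then I2, THF, −78 → −20 °C
Reagents that add atoms: iodine, II
Why: Hydroxyl-directed trans-hydroalumination of the propargylic alcohol, in which the C10 alkoxide holds aluminium, hydride goes to C11 and aluminium ends on C12 within a five-membered C10–O–Al–C12 ring, and iodine replaces aluminium with retention to give the Z-alkenyl iodide with iodine cis to C10; the silyl-protected C14 oxygen cannot compete as a directing group.

Step 19
Reactants: 28 alkenyl iodide diol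
Product: 29 (1Z,3E,7E,11E,9R,10R,14S)-14-(tert-butyldimethylsilyloxy)-4,8,12-trimethyl-1-(prop-1-en-2-yl)cyclotetradeca-1,3,7,11-tetraene-9,10-diol
Conditions: Me2Zn (5 equiv), Pd(PPh3)4 (10 mol%), THF, 0 → 50 °C
Reagents that add atoms: dimethylzinc, C[Zn]C
Why: Negishi cross-coupling of the alkenyl iodide with Me2Zn proceeds with retention, so methyl is cis to C10 and the E-C11=C12 alkene results; excess Me2Zn covers the two hydroxyl groups.

Step 20
Reactants: 29 methylated diol
Product: 30 (1Z,3E,7E,11E,9R,10R,14S)-14-(tert-butyldimethylsilyloxy)-9,10-(isopropylidenedioxy)-4,8,12-trimethyl-1-(prop-1-en-2-yl)cyclotetradeca-1,3,7,11-tetraene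
Conditions: Me2C(OMe)2, pyridinium p-toluenesulfonate (cat.), CH2Cl2, rt
Reagents that add atoms: 2,2-dimethoxypropane, COC(C)(C)OC
Why: Acid-catalysed transketalisation re-protects the 1,2-diol as the trans-dioxolane so that C14–OH can be handled alone.

Step 21
Reactants: 30 silyl ether ketal
Product: 31 (1Z,3E,7E,11E,9R,10R,14S)-9,10-(isopropylidenedioxy)-4,8,12-trimethyl-1-(prop-1-en-2-yl)cyclotetradeca-1,3,7,11-tetraen-14-ol
Conditions: Bu4NF, THF, 0 °C → rt
Reagents that add atoms: none
Why: Fluoride-induced desilylation frees C14–OH; the ketal is stable to Bu4NF.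

Step 22
Reactants: 31 C14 alcohol ketal
Product: 32 (1Z,3E,7E,11E,9R,10R,14S)-9,10-(isopropylidenedioxy)-4,8,12-trimethyl-1-(prop-1-en-2-yl)cyclotetradeca-1,3,7,11-tetraen-14-yl acetate
Conditions: Ac2O, pyridine, 4-(dimethylamino)pyridine (cat.), CH2Cl2, 0 °C → rt
Reagents that add atoms: acetic anhydride, CC(=O)OC(C)=O
Why: Nucleophile-catalysed acetylation of the secondary allylic alcohol with retention at C14.

Step 23
Reactants: 32 acetate ketal
Product: 33 (1Z,3E,7E,11E,9R,10R,14S)-9,10-dihydroxy-4,8,12-trimethyl-1-(prop-1-en-2-yl)cyclotetradeca-1,3,7,11-tetraen-14-yl acetate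
Conditions: AcOH/H2O (4:1), 35–40 °C
Reagents that add atoms: none
Why: Mild acid-catalysed ketal hydrolysis releases the C9,C10 diol; acetic acid should be too weak to ionise or hydrolyse the allylic acetate at this temperature.

**Compound list**

1 | dimethyl (4S,5S)-2,2-dimethyl-1,3-dioxolane-4,5-dicarboxylate (dimethyl 2,3-O-isopropylidene-D-tartrate) | COC(=O)[C@H]1OC(C)(C)O[C@@H]1C(=O)OC | starting material
2 | (4S,5S)-N4,N5-dimethoxy-N4,N5,2,2-tetramethyl-1,3-dioxolane-4,5-dicarboxamide | CON(C)C(=O)[C@H]1OC(C)(C)O[C@@H]1C(=O)N(C)OC | intermediate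
3 | (4S,5S)-5-acetyl-N-methoxy-N,2,2-trimethyl-1,3-dioxolane-4-carboxamide | CC(=O)[C@H]1OC(C)(C)O[C@@H]1C(=O)N(C)OC | intermediate
4 | ethyl (2E)-3-[(4R,5S)-5-[methoxy(methyl)carbamoyl]-2,2-dimethyl-1,3-dioxolan-4-yl]but-2-enoate | CCOC(=O)/C=C(\C)[C@H]1OC(C)(C)O[C@@H]1C(=O)N(C)OC | intermediate
5 | (4S,5R)-5-[(2E)-4-hydroxybut-2-en-2-yl]-2,2-dimethyl-1,3-dioxolane-4-carbaldehyde | OC/C=C(\C)[C@H]1OC(C)(C)O[C@@H]1C=O | intermediate
6 | (2E)-3-[(4R,5R)-5-ethynyl-2,2-dimethyl-1,3-dioxolan-4-yl]but-2-en-1-ol | OC/C=C(\C)[C@H]1OC(C)(C)O[C@@H]1C#C | intermediate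
7 | (4R,5R)-4-[(2E)-4-bromobut-2-en-2-yl]-5-ethynyl-2,2-dimethyl-1,3-dioxolane | BrC/C=C(\C)[C@H]1OC(C)(C)O[C@@H]1C#C | intermediate
8 | lithium acetylide of the C5–C6 alkylation product (lithium on the ethynyl terminus at C10) | C[Si](C)(C)C#CCC/C=C(\C)[C@H]1OC(C)(C)O[C@@H]1C#C[Li] | intermediate
9 | trimethyl{(5E)-6-[(4R,5R)-2,2-dimethyl-5-(prop-1-yn-1-yl)-1,3-dioxolan-4-yl]hept-5-en-1-yn-1-yl}silane | C[Si](C)(C)C#CCC/C=C(\C)[C@H]1OC(C)(C)O[C@@H]1C#CC | intermediate
10 | (4R,5R)-4-[(2E)-hept-2-en-6-yn-2-yl]-2,2-dimethyl-5-(prop-1-yn-1-yl)-1,3-dioxolane (west C3–C11 enediyne) | C#CCC/C=C(\C)[C@H]1OC(C)(C)O[C@@H]1C#CC | intermediate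
11 | methyl (2S)-oxirane-2-carboxylate (methyl (S)-glycidate) | COC(=O)[C@@H]1CO1 | starting material
12 | propyne | CC#C | starting material
13 | prop-1-ynyllithium | [Li]C#CC | intermediate
14 | methyl (2S)-2-hydroxyhex-4-ynoate | CC#CC[C@H](O)C(=O)OC | intermediate
15 | methyl (2S)-2-[(triethylsilyl)oxy]hex-4-ynoate | CC#CC[C@H](O[Si](CC)(CC)CC)C(=O)OC | intermediate
16 | (2S)-2-[(triethylsilyl)oxy]hex-4-ynal | CC#CC[C@H](O[Si](CC)(CC)CC)C=O | intermediate
17 | triethyl{[(3S)-hepta-1,5-diyn-3-yl]oxy}silane | CC#CC[C@H](O[Si](CC)(CC)CC)C#C | intermediate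
18 | (3S)-hepta-1,5-diyn-3-ol | CC#CC[C@H](O)C#C | intermediate
19 | isopropenylmagnesium bromide | C=C(C)[Mg]Br | starting material
20 | cyclic alkenylmagnesium alkoxide (five-membered C14–O–Mg–C2=C1 ring, isopropenyl on C1) | CC#CC[C@@H]1O[Mg]C=C1C(C)=C | intermediate
21 | (1Z,3S)-1-iodo-2-(prop-1-en-2-yl)hept-1-en-5-yn-3-ol | CC#CC[C@H](O)/C(C(C)=C)=C\I | intermediate
22 | tert-butyl{[(1Z,3S)-1-iodo-2-(prop-1-en-2-yl)hept-1-en-5-yn-3-yl]oxy}dimethylsilane (east C12–C2 iodide) | CC#CC[C@H](O[Si](C)(C)C(C)(C)C)/C(C(C)=C)=C\I | intermediate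
23 | (E)-alkenyldimethylalane from 10 (AlMe2 on C3, methyl on C4) | C[Al](C)/C=C(\C)CC/C=C(\C)[C@H]1OC(C)(C)O[C@@H]1C#CC | intermediate
24 | methyl-capped seco-diyne, (4R,5R)-4-[(2E,6E,8Z,10S)-10-(tert-butyldimethylsilyloxy)-6-methyl-9-(prop-1-en-2-yl)tetradeca-2,6,8-trien-12-yn-2-yl]-2,2-dimethyl-5-(prop-1-yn-1-yl)-1,3-dioxolane | CC#CC[C@H](O[Si](C)(C)C(C)(C)C)/C(C(C)=C)=C\C=C(/C)CC/C=C(\C)[C@H]1OC(C)(C)O[C@@H]1C#CC | intermediate
25 | 14-membered C11≡C12 cycloalkyne, (1Z,3E,7E,9R,10R,14S)-14-(tert-butyldimethylsilyloxy)-9,10-(isopropylidenedioxy)-4,8-dimethyl-1-(prop-1-en-2-yl)cyclotetradeca-1,3,7-trien-11-yne | C=C(C)/C1=C/C=C(\C)CC/C=C(\C)[C@H]2OC(C)(C)O[C@@H]2C#CC[C@@H]1O[Si](C)(C)C(C)(C)C | intermediate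
26 | (1Z,3E,7E,9R,10R,14S)-14-(tert-butyldimethylsilyloxy)-4,8-dimethyl-1-(prop-1-en-2-yl)cyclotetradeca-1,3,7-trien-11-yne-9,10-diol | C=C(C)/C1=C/C=C(\C)CC/C=C(\C)[C@@H](O)[C@H](O)C#CC[C@@H]1O[Si](C)(C)C(C)(C)C | intermediate
27 | cyclic alkenylalanate (sodium salt; five-membered C10–O–Al–C12=C11 ring, two 2-methoxyethoxy groups on aluminium, C9 as sodium alkoxide) | C=C(C)/C1=C/C=C(\C)CC/C=C(\C)[C@@H]([O-])[C@@H]2O[Al-](OCCOC)(OCCOC)C(C[C@@H]1O[Si](C)(C)C(C)(C)C)=C2.[Na+].[Na+] | intermediate
28 | (1Z,3E,7E,11Z,9R,10R,14S)-14-(tert-butyldimethylsilyloxy)-12-iodo-4,8-dimethyl-1-(prop-1-en-2-yl)cyclotetradeca-1,3,7,11-tetraene-9,10-diol | C=C(C)/C1=C/C=C(\C)CC/C=C(\C)[C@@H](O)[C@H](O)/C=C(\I)C[C@@H]1O[Si](C)(C)C(C)(C)C | intermediate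
29 | (1Z,3E,7E,11E,9R,10R,14S)-14-(tert-butyldimethylsilyloxy)-4,8,12-trimethyl-1-(prop-1-en-2-yl)cyclotetradeca-1,3,7,11-tetraene-9,10-diol | C=C(C)/C1=C/C=C(\C)CC/C=C(\C)[C@@H](O)[C@H](O)/C=C(\C)C[C@@H]1O[Si](C)(C)C(C)(C)C | intermediate
30 | (1Z,3E,7E,11E,9R,10R,14S)-14-(tert-butyldimethylsilyloxy)-9,10-(isopropylidenedioxy)-4,8,12-trimethyl-1-(prop-1-en-2-yl)cyclotetradeca-1,3,7,11-tetraene | C=C(C)/C1=C/C=C(\C)CC/C=C(\C)[C@H]2OC(C)(C)O[C@@H]2/C=C(\C)C[C@@H]1O[Si](C)(C)C(C)(C)C | intermediate
31 | (1Z,3E,7E,11E,9R,10R,14S)-9,10-(isopropylidenedioxy)-4,8,12-trimethyl-1-(prop-1-en-2-yl)cyclotetradeca-1,3,7,11-tetraen-14-ol | C=C(C)/C1=C/C=C(\C)CC/C=C(\C)[C@H]2OC(C)(C)O[C@@H]2/C=C(\C)C[C@@H]1O | intermediate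
32 | (1Z,3E,7E,11E,9R,10R,14S)-9,10-(isopropylidenedioxy)-4,8,12-trimethyl-1-(prop-1-en-2-yl)cyclotetradeca-1,3,7,11-tetraen-14-yl acetate | C=C(C)/C1=C/C=C(\C)CC/C=C(\C)[C@H]2OC(C)(C)O[C@@H]2/C=C(\C)C[C@@H]1OC(C)=O | intermediate
33 | (1Z,3E,7E,11E,9R,10R,14S)-9,10-dihydroxy-4,8,12-trimethyl-1-(prop-1-en-2-yl)cyclotetradeca-1,3,7,11-tetraen-14-yl acetate | C=C(C)/C1=C/C=C(\C)CC/C=C(\C)[C@@H](O)[C@H](O)/C=C(\C)C[C@@H]1OC(C)=O | target

**Count and risks**

Total step count: 23. Longest linear sequence: 17 steps (steps 1–8, then 15–23); the east branch (steps 9–14) is 6 steps.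

Steps most likely to fail:

Step 15. What may go wrong is competing carbometalation of the two methyl-capped alkynes, opening of the ketal by the Lewis-acidic aluminium reagent, or transfer of methyl instead of alkenyl in the coupling. The fallback sets out from 10 and avoids aluminium altogether. Copper-catalysed methylboration of the terminal alkyne (CuCl, Xantphos, NaOt-Bu, B2pin2, MeI, THF, rt) should add boron to C3 and methyl to C4 in a syn sense, giving the E-alkenyl pinacol boronate F1. Suzuki–Miyaura coupling of it with iodide 22 (Pd(dppf)Cl2, Cs2CO3, THF/H2O, 40 °C) would form the C2–C3 bond with retention and return to the route at 24.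

Step 16. What may go wrong is intermolecular metathesis to oligomers, or stalling because the rigid trans-fused ketal holds the two propynyl ends apart or its oxygens slow the catalyst. The fallback keeps the C11≡C12 ring closure but changes the substrate, setting out from 24. Hydrolysis of the ketal (AcOH/H2O, 40 °C) would give the seco-diyne diol F2, and silylation (Et3SiOTf, 2,6-lutidine, CH2Cl2, −78 °C) the conformationally free bis(triethylsilyl) ether F3. Ring-closing alkyne metathesis with the same molybdenum alkylidyne would then give the bis(triethylsilyl) cycloalkyne F4. Selective removal of the two triethylsilyl groups (pyridinium p-toluenesulfonate, MeOH, 0 °C) spares the C14 silyl ether and returns to the route at 26.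

Step 23. What may go wrong is ionisation or solvolysis of the acetate, which sits on a carbon allylic to the cross-conjugated triene, or incomplete hydrolysis of the trans-ketal under acid mild enough to spare it. The fallback sets out from 29 and needs no acid. Desilylation (Bu4NF, THF) would give the triol F5. In one flask, phenylboronic acid (toluene, MgSO4, rt) should then mask the 1,2-diol as the cyclic phenylboronate F6, Ac2O/pyridine/4-(dimethylamino)pyridine would acetylate the remaining C14 hydroxyl to the acetate boronate F7, and exchange with pinacol would release the diol. This comes back to the route at 33.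

Further compounds
F1 | step 15 | 2-{(1E,5E)-2-methyl-6-[(4R,5R)-2,2-dimethyl-5-(prop-1-yn-1-yl)-1,3-dioxolan-4-yl]hepta-1,5-dien-1-yl}-4,4,5,5-tetramethyl-1,3,2-dioxaborolane | CC1(C)OB(/C=C(\C)CC/C=C(\C)[C@H]2OC(C)(C)O[C@@H]2C#CC)OC1(C)C
F2 | step 16 | seco-diyne diol (24 without the ketal; free C9 and C10 hydroxyls) | CC#CC[C@H](O[Si](C)(C)C(C)(C)C)/C(C(C)=C)=C\C=C(/C)CC/C=C(\C)[C@@H](O)[C@H](O)C#CC
F3 | step 16 | seco-diyne 9,10-bis(triethylsilyl) ether | CC#CC[C@H](O[Si](C)(C)C(C)(C)C)/C(C(C)=C)=C\C=C(/C)CC/C=C(\C)[C@@H](O[Si](CC)(CC)CC)[C@H](O[Si](CC)(CC)CC)C#CC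
F4 | step 16 | 14-membered cycloalkyne 9,10-bis(triethylsilyl) ether with C14 tert-butyldimethylsilyl ether | C=C(C)/C1=C/C=C(\C)CC/C=C(\C)[C@@H](O[Si](CC)(CC)CC)[C@H](O[Si](CC)(CC)CC)C#CC[C@@H]1O[Si](C)(C)C(C)(C)C
F5 | step 23 | (1Z,3E,7E,11E,9R,10R,14S)-4,8,12-trimethyl-1-(prop-1-en-2-yl)cyclotetradeca-1,3,7,11-tetraene-9,10,14-triol | C=C(C)/C1=C/C=C(\C)CC/C=C(\C)[C@@H](O)[C@H](O)/C=C(\C)C[C@@H]1O
F6 | step 23 | 9,10-O-(phenylboranediyl) derivative of the triol (cyclic phenylboronate, free C14 hydroxyl) | C=C(C)/C1=C/C=C(\C)CC/C=C(\C)[C@H]2OB(c3ccccc3)O[C@@H]2/C=C(\C)C[C@@H]1O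
F7 | step 23 | 14-O-acetyl-9,10-O-(phenylboranediyl) derivative of the triol | C=C(C)/C1=C/C=C(\C)CC/C=C(\C)[C@H]2OB(c3ccccc3)O[C@@H]2/C=C(\C)C[C@@H]1OC(C)=O
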